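(The readings stem from a simulated flask on assumed constants.)

**Product ledger.** X is the last entry in a ledger of the limiting reagent, the charge smaller in moles. I ask how much of that charge reaches X in the time given.

| flask | L | E | remark | time |
|---|---|---|---|---|
| dusk | 1.2 M | 1.1 M | run made earlier |  |
| amber | 1.1 M | 1.10 M |  | 5.0 min |
| grey | 1.5 M | 0.400 M |  | 20 min |

dusk run (percent of the L charged): time / min: X / % = 0.500: 2.6; 1.00: 4.4; 1.50: 4.1; 2.00: 9.1; 2.50: 11.0; 3.00: 16.9

(standard deviation of a reading: 1 percentage point)

- candidate steps: G -> J; L + E <-> Z; Z -> G; J <-> X

1. the winner by amount of X, in percent of the L charged; "neither" if no more than 2 percentage points parts them (amber / grey / neither)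
2. how much X is there at the end, in percent of the L charged: amber
3. how much X is there at the end, in percent of the L charged: grey

**Closing entries.** Each mole of E that binds L passes along Z, G, J and X, so the charge equals free reagent plus those four entries. The ceiling on X, as a share of L charged, is the smaller charge over L: 91.7% in dusk, 100% in amber and 26.7% in grey, where E is limiting.

**Pool constant.** I treat Z, G and J as one pool, assumed full soon after mixing and emptying into X; dusk shows no plateau. Dusk's last reading, 16.9% at 3.00 min, taken per minute and divided by the full pool, gives a first round of 0.0615 min⁻¹. Putting that answer back, the mean pool in my reckoning comes out smaller, lowered by half the X made. The pool constant k_p, the fraction of the pool entering X per minute, becomes 0.0677 min⁻¹, a value read from one reading with scatter 1 percentage point.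

**My reckoning.** X is the ceiling times 1 − exp(−k_p t). That gives 28.7% for amber at 5.0 min and 19.8% for grey at 20 min, so by my reckoning amber leads by 8.9 points.

**The forecast.** It gives 26% for amber, lower than mine, and 20% for grey, and names amber: “Amber probably wins.”

**The flask.** Amber gives 31.4% and grey 20.9%, so amber wins, and my amber figure is 2.7 points lower.

    G → J (k = 0.00208 s⁻¹)
    L + E ⇌ Z (K = 3.00 M⁻¹, k = 0.155 M⁻¹ s⁻¹)
    Z → G (k = 0.0457 s⁻¹)
    J ⇌ X (K = 6.20, k = 0.0859 s⁻¹)

In amber, half of the Z → G turnover up to 5.0 min is done by 0.553 min, whereas the half-life of G by G → J alone is 5.6 min, ten times that time. At 5.00 min amber holds G at 57.0% of the L charged, more than X. For the flask like amber but with 0.28 M of E, the ceiling of 25.5% and k_p reckon 7.31%, and that flask gives 8.93%.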